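**Strategy.** Without its O-methyl group, ring A has a mirror plane through C2 and C5: oxygens on C1 and C3, identical 4-hydroxybenzyl groups on C4 and C6, and the ring B arm on C5. The ring is therefore built as a symmetric 4,6-dibenzyl-5-alkylcyclohexane-1,3-dione, desymmetrised by mono-O-methylation and aromatised late. A single Michael–Claisen annulation forms it: the anion of a benzylmalonate attacks the β-carbon of an α-benzylated methyl enone (C5–C6), and the acetyl enolate then acylates on one malonate ester (C1–C2). The precursor is the benzyl-protected (E)-3-benzylhex-3-en-2-one with ring B at its chain end. Methyl malonate esters are chosen to ease the Claisen closure and the later ester removal.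

Key step: step 8

Assumption: 4-(benzyloxy)phenylmagnesium bromide is used as a purchased THF solution; the target has no stereocentre, so all sp3 stereocentres of intermediates are carried as racemates or diastereomer mixtures, and aromatisation of ring A erases them.

Abbreviation used in step names: ArB = 3-(benzyloxy)-4-[4-(benzyloxy)benzyl]phenyl (protected ring B). Full names are in the compound list.

**Route**

Step 1
Reactants: 1 4-bromo-2-hydroxybenzaldehyde
Product: 2 2-(benzyloxy)-4-bromobenzaldehyde
Conditions: BnBr, K2CO3, DMF, rt to 50 °C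
Reagents that add atoms: benzyl bromide, BrCc1ccccc1
Why: Williamson ether synthesis on the phenoxide; the aldehyde and the aryl bromide are inert to K2CO3 and benzyl bromide.

Step 2
Reactants: 2 2-(benzyloxy)-4-bromobenzaldehyde; 3 4-(benzyloxy)phenylmagnesium bromide
Product: 4 [2-(benzyloxy)-4-bromophenyl][4-(benzyloxy)phenyl]methanol (racemate)
Conditions: THF, 0 °C; then sat. aq. NH4Cl
Reagents that add atoms: none
Why: Grignard addition to the aldehyde, which is far faster than any exchange at the aryl bromide at 0 °C; the carbinol stereocentre is formed racemic and is removed in step 3.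

Step 3
Reactants: 4 [2-(benzyloxy)-4-bromophenyl][4-(benzyloxy)phenyl]methanol
Product: 5 2-(benzyloxy)-1-[4-(benzyloxy)benzyl]-4-bromobenzene
Conditions: Et3SiH, CF3CO2H, CH2Cl2, 0 °C
Reagents that add atoms: none
Why: Ionic hydrogenation; the diarylmethyl cation is stabilised by para- and ortho-alkoxy groups and is captured by the silane, while aryl benzyl ethers and the aryl bromide tolerate short exposure to cold acid.

Step 4
Reactants: 5 2-(benzyloxy)-1-[4-(benzyloxy)benzyl]-4-bromobenzene; 6 allyl alcohol
Product: 7 3-(ArB)propanal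
Conditions: Pd(OAc)2 (cat.), Bu4NCl, NaHCO3, DMF, 80–90 °C
Reagents that add atoms: none
Why: Jeffery-type Heck arylation of allyl alcohol; the aryl group adds to the terminal alkene carbon and β-hydride elimination toward the carbinol carbon gives the enol, hence the 3-arylpropanal directly, at an aryl bromide with no ortho substituent.

Step 5
Reactants: 8 diethyl (2-oxopropyl)phosphonate; 9 4-(benzyloxy)benzyl chloride
Product: 10 diethyl {1-[4-(benzyloxy)phenyl]-3-oxobutan-2-yl}phosphonate (racemate)
Conditions: NaH, THF, 0 °C; then 9, NaI (cat.), THF/DMF, rt to 50 °C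
Reagents that add atoms: none
Why: C-alkylation of the β-ketophosphonate sodium enolate with an activated benzylic chloride; the more hindered product anion resists a second alkylation, and the new stereocentre is lost in step 6.

Step 6
Reactants: 10 diethyl {1-[4-(benzyloxy)phenyl]-3-oxobutan-2-yl}phosphonate; 7 3-(ArB)propanal
Product: 11 (3E)-3-[4-(benzyloxy)benzyl]-6-(ArB)hex-3-en-2-one
Conditions: Ba(OH)2·8H2O, THF/H2O (40:1), rt
Reagents that add atoms: none
Why: Horner–Wadsworth–Emmons olefination under mild Ba(OH)2 conditions suited to α-branched β-ketophosphonates and enolisable aldehydes; the E isomer (acetyl trans to the chain) should dominate, and any Z isomer is equally usable because step 8 destroys the alkene geometry.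

Step 7
Reactants: 12 dimethyl malonate; 9 4-(benzyloxy)benzyl chloride
Product: 13 dimethyl 2-[4-(benzyloxy)benzyl]malonate
Conditions: NaH (1 equiv), 12 (2.5 equiv), THF, 0 °C; then 9, THF/DMF, rt
Reagents that add atoms: none
Why: Malonic ester alkylation; excess malonate suppresses dialkylation and the aprotic medium avoids solvolysis of the 4-alkoxybenzyl chloride.

Step 8
Reactants: 11 (3E)-3-[4-(benzyloxy)benzyl]-6-(ArB)hex-3-en-2-one; 13 dimethyl 2-[4-(benzyloxy)benzyl]malonate
Product: 15 methyl 1,3-bis[4-(benzyloxy)benzyl]-2-[2-(ArB)ethyl]-4,6-dioxocyclohexane-1-carboxylate (diastereomer mixture), via acyclic Michael adduct 14 (not isolated)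
Conditions: NaOMe (1.5 equiv), MeOH/THF, 65–70 °C, prolonged; then 1 M HCl
Reagents that add atoms: none
Why: Methoxide deprotonates 13, whose anion adds reversibly in the 1,4-sense to C4 of enone 11 (the C5–C6 bond of ring A) to give keto diester 14; the acetyl methyl enolate of 14 then attacks one malonate ester and expels methoxide (the C1–C2 bond of ring A). The closest known reaction is the classical Michael–Claisen synthesis of 4-carboalkoxycyclohexane-1,3-diones from enones and malonates, used for 5-alkylresorcinol precursors and, with alkylmalonates, for 4-substituted diones; here both partners are more hindered. Ring A closes by a 6-(enolendo)-exo-trig Claisen acylation, which is a favoured mode. The three new stereocentres (C1, C2 and C3 of 15) are not controlled and need not be, since C3 is epimerisable and all three disappear on aromatisation. Only constitutional selectivity is required: the stabilised malonate under equilibrating conditions gives 1,4-addition because 1,2-adducts revert, and ring closure can only come from the acetyl methyl group because the enolate at the benzyl-bearing α-carbon would have to form a four-membered ring. Irreversible deprotonation of the acidic 1,3-dione product by methoxide pulls the unfavourable Michael equilibrium forward.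

Step 9
Reactants: 15 methyl 1,3-bis[4-(benzyloxy)benzyl]-2-[2-(ArB)ethyl]-4,6-dioxocyclohexane-1-carboxylate
Product: 17 4,6-bis[4-(benzyloxy)benzyl]-5-[2-(ArB)ethyl]cyclohexane-1,3-dione (diastereomer mixture), via dioxo carboxylic acid 16 (not isolated)
Conditions: KOH, H2O/1,4-dioxane, reflux; then HCl to pH 1, 60 °C
Reagents that add atoms: water, O
Why: Saponification followed by β-keto acid decarboxylation; under hydroxide the dione is present as its enolate, which protects the ring from retro-Claisen cleavage while the methyl ester is hydrolysed, and the free acid 16, whose hydroxyl oxygen comes from water, loses that oxygen again as carbon dioxide on warming in acid.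

Step 10
Reactants: 17 4,6-bis[4-(benzyloxy)benzyl]-5-[2-(ArB)ethyl]cyclohexane-1,3-dione
Product: 18 4,6-bis[4-(benzyloxy)benzyl]-5-[2-(ArB)ethyl]-3-methoxycyclohex-2-en-1-one (diastereomer mixture)
Conditions: HC(OMe)3, TsOH·H2O (cat.), MeOH, rt to 50 °C
Reagents that add atoms: trimethyl orthoformate, COC(OC)OC
Why: Acid-catalysed enol etherification of a cyclic 1,3-dione, which gives O-methylation only and stops at the vinylogous ester; the dione is constitutionally symmetric, so either carbonyl leads to the same constitution and one methoxy group is installed without touching C2.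

Step 11
Reactants: 18 4,6-bis[4-(benzyloxy)benzyl]-5-[2-(ArB)ethyl]-3-methoxycyclohex-2-en-1-one
Product: 21 2,4-bis[4-(benzyloxy)benzyl]-3-[2-(ArB)ethyl]-5-methoxyphenol, via silyl dienol ether 19 (not isolated), via cyclohexadienone keto tautomer 20 (not isolated)
Conditions: LiN(iPr)2, Me3SiCl, THF, −78 °C; non-aqueous work-up; then Pd(OAc)2 (1.1 equiv), MeCN/CH2Cl2, rt
Reagents that add atoms: chlorotrimethylsilane, C[Si](C)(C)Cl
Why: Saegusa–Ito oxidation; kinetic α'-deprotonation of the vinylogous ester at C6 and O-silylation give 19, divalent palladium forms the oxa-π-allyl species with loss of the silyl group as trimethylsilyl acetate, and β-hydride elimination gives dienone 20, the keto tautomer of the phenol, which aromatises at once, while any exocyclic benzylidene isomer should be drawn into the same arene by palladium hydride re-addition and the benzyl ethers and diarylmethane CH2 groups are inert to Pd(OAc)2 at rt.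

Step 12
Reactants: 21 2,4-bis[4-(benzyloxy)benzyl]-3-[2-(ArB)ethyl]-5-methoxyphenol
Product: 22 3-{2-[3-hydroxy-4-(4-hydroxybenzyl)phenyl]ethyl}-2,4-bis(4-hydroxybenzyl)-5-methoxyphenol (CNP0207338.0)
Conditions: H2 (1 atm), 10% Pd/C, THF/MeOH, rt
Reagents that add atoms: none
Why: Hydrogenolysis of the four aryl benzyl ethers; the aryl methyl ether, the diarylmethane and the dihydrostilbene-type C–C bonds are stable under these conditions.

**Compound list**

1 | 4-bromo-2-hydroxybenzaldehyde | O=Cc1ccc(Br)cc1O | starting material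
2 | 2-(benzyloxy)-4-bromobenzaldehyde | O=Cc1ccc(Br)cc1OCc1ccccc1 | intermediate
3 | 4-(benzyloxy)phenylmagnesium bromide | Br[Mg]c1ccc(OCc2ccccc2)cc1 | starting material
4 | [2-(benzyloxy)-4-bromophenyl][4-(benzyloxy)phenyl]methanol (racemate) | OC(c1ccc(OCc2ccccc2)cc1)c1ccc(Br)cc1OCc1ccccc1 | intermediate
5 | 2-(benzyloxy)-1-[4-(benzyloxy)benzyl]-4-bromobenzene | Brc1ccc(Cc2ccc(OCc3ccccc3)cc2)c(OCc2ccccc2)c1 | intermediate
6 | allyl alcohol (prop-2-en-1-ol) | C=CCO | starting material
7 | 3-{3-(benzyloxy)-4-[4-(benzyloxy)benzyl]phenyl}propanal | O=CCCc1ccc(Cc2ccc(OCc3ccccc3)cc2)c(OCc2ccccc2)c1 | intermediate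
8 | diethyl (2-oxopropyl)phosphonate | CCOP(=O)(CC(C)=O)OCC | starting material
9 | 4-(benzyloxy)benzyl chloride | ClCc1ccc(OCc2ccccc2)cc1 | starting material
10 | diethyl {1-[4-(benzyloxy)phenyl]-3-oxobutan-2-yl}phosphonate (racemate) | CCOP(=O)(OCC)C(Cc1ccc(OCc2ccccc2)cc1)C(C)=O | intermediate
11 | (3E)-3-[4-(benzyloxy)benzyl]-6-{3-(benzyloxy)-4-[4-(benzyloxy)benzyl]phenyl}hex-3-en-2-one | CC(=O)/C(Cc1ccc(OCc2ccccc2)cc1)=C/CCc1ccc(Cc2ccc(OCc3ccccc3)cc2)c(OCc2ccccc2)c1 | intermediate
12 | dimethyl malonate | COC(=O)CC(=O)OC | starting material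
13 | dimethyl 2-[4-(benzyloxy)benzyl]malonate | COC(=O)C(Cc1ccc(OCc2ccccc2)cc1)C(=O)OC | intermediate
14 | dimethyl 2-[4-(benzyloxy)benzyl]-2-(2-[4-(benzyloxy)benzyl]-1-{2-[3-(benzyloxy)-4-(4-(benzyloxy)benzyl)phenyl]ethyl}-3-oxobutyl)malonate (diastereomer mixture) | COC(=O)C(Cc1ccc(OCc2ccccc2)cc1)(C(=O)OC)C(CCc1ccc(Cc2ccc(OCc3ccccc3)cc2)c(OCc2ccccc2)c1)C(Cc1ccc(OCc2ccccc2)cc1)C(C)=O | intermediate
15 | methyl 1,3-bis[4-(benzyloxy)benzyl]-2-{2-[3-(benzyloxy)-4-(4-(benzyloxy)benzyl)phenyl]ethyl}-4,6-dioxocyclohexane-1-carboxylate (diastereomer mixture) | COC(=O)C1(Cc2ccc(OCc3ccccc3)cc2)C(=O)CC(=O)C(Cc2ccc(OCc3ccccc3)cc2)C1CCc1ccc(Cc2ccc(OCc3ccccc3)cc2)c(OCc2ccccc2)c1 | intermediate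
16 | 1,3-bis[4-(benzyloxy)benzyl]-2-{2-[3-(benzyloxy)-4-(4-(benzyloxy)benzyl)phenyl]ethyl}-4,6-dioxocyclohexane-1-carboxylic acid (diastereomer mixture) | OC(=O)C1(Cc2ccc(OCc3ccccc3)cc2)C(=O)CC(=O)C(Cc2ccc(OCc3ccccc3)cc2)C1CCc1ccc(Cc2ccc(OCc3ccccc3)cc2)c(OCc2ccccc2)c1 | intermediate
17 | 4,6-bis[4-(benzyloxy)benzyl]-5-{2-[3-(benzyloxy)-4-(4-(benzyloxy)benzyl)phenyl]ethyl}cyclohexane-1,3-dione (diastereomer mixture) | O=C1CC(=O)C(Cc2ccc(OCc3ccccc3)cc2)C(CCc2ccc(Cc3ccc(OCc4ccccc4)cc3)c(OCc3ccccc3)c2)C1Cc1ccc(OCc2ccccc2)cc1 | intermediate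
18 | 4,6-bis[4-(benzyloxy)benzyl]-5-{2-[3-(benzyloxy)-4-(4-(benzyloxy)benzyl)phenyl]ethyl}-3-methoxycyclohex-2-en-1-one (diastereomer mixture) | COC1=CC(=O)C(Cc2ccc(OCc3ccccc3)cc2)C(CCc2ccc(Cc3ccc(OCc4ccccc4)cc3)c(OCc3ccccc3)c2)C1Cc1ccc(OCc2ccccc2)cc1 | intermediate
19 | {[2,4-bis(4-(benzyloxy)benzyl)-3-{2-[3-(benzyloxy)-4-(4-(benzyloxy)benzyl)phenyl]ethyl}-5-methoxycyclohexa-1,5-dien-1-yl]oxy}trimethylsilane (diastereomer mixture) | COC1=CC(O[Si](C)(C)C)=C(Cc2ccc(OCc3ccccc3)cc2)C(CCc2ccc(Cc3ccc(OCc4ccccc4)cc3)c(OCc3ccccc3)c2)C1Cc1ccc(OCc2ccccc2)cc1 | intermediate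
20 | 2,4-bis[4-(benzyloxy)benzyl]-3-{2-[3-(benzyloxy)-4-(4-(benzyloxy)benzyl)phenyl]ethyl}-5-methoxycyclohexa-2,5-dien-1-one (racemate) | COC1=CC(=O)C(Cc2ccc(OCc3ccccc3)cc2)=C(CCc2ccc(Cc3ccc(OCc4ccccc4)cc3)c(OCc3ccccc3)c2)C1Cc1ccc(OCc2ccccc2)cc1 | intermediate
21 | 2,4-bis[4-(benzyloxy)benzyl]-3-{2-[3-(benzyloxy)-4-(4-(benzyloxy)benzyl)phenyl]ethyl}-5-methoxyphenol | COc1cc(O)c(Cc2ccc(OCc3ccccc3)cc2)c(CCc2ccc(Cc3ccc(OCc4ccccc4)cc3)c(OCc3ccccc3)c2)c1Cc1ccc(OCc2ccccc2)cc1 | intermediate
22 | 3-{2-[3-hydroxy-4-(4-hydroxybenzyl)phenyl]ethyl}-2,4-bis(4-hydroxybenzyl)-5-methoxyphenol | COc1cc(O)c(Cc2ccc(O)cc2)c(CCc2ccc(Cc3ccc(O)cc3)c(O)c2)c1Cc1ccc(O)cc1 | target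

**Step count and risk**

Total steps: 12. Longest linear sequence: 10 steps (1, 2, 3, 4, 6, 8, 9, 10, 11, 12); steps 5 and 7 supply the two side fragments.

Steps most likely to fail:

1. Step 8. The conjugate addition joins a tertiary malonate anion to a trisubstituted enone and may revert faster than the ring closes, while base-induced self-condensation of the enone consumes material. Fallback from 11: the donor is made smaller by running the same NaOMe/MeOH annulation with dimethyl malonate 12 itself, the unhindered classical case, to give methyl 3-[4-(benzyloxy)benzyl]-2-{2-[3-(benzyloxy)-4-(4-(benzyloxy)benzyl)phenyl]ethyl}-4,6-dioxocyclohexane-1-carboxylate F1. Its dianion (LiN(iPr)2, 2.2 equiv, THF, −78 to 0 °C; dione enolate plus ester enolate at C1) is then C-benzylated at C1, the more basic site, with chloride 9. This returns to the route at 15.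

2. Step 11. Palladation of the crowded, tetrasubstituted enol silane may be slow, so that protodesilylation back to the enone competes, or elimination toward the exocyclic benzylic position may not be followed by isomerisation into the ring. Fallback from 18: the lithium enolate (LiN(iPr)2, THF, −78 °C) is trapped with PhSeCl to give 4,6-bis[4-(benzyloxy)benzyl]-5-{2-[3-(benzyloxy)-4-(4-(benzyloxy)benzyl)phenyl]ethyl}-3-methoxy-6-(phenylselanyl)cyclohex-2-en-1-one F2. Oxidation (H2O2, pyridine, CH2Cl2, 0 °C) and syn-elimination of the selenoxide, followed by brief base treatment to isomerise any benzylidene isomer, lead through dienone 20 back to the route at 21.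

3. Step 9. Hydrolysis of the ester on a quaternary carbon next to an anionic dione may stall, and forcing hydroxide conditions may open the ring. Fallback from 15: Krapcho dealkoxycarbonylation (LiCl, wet DMSO, 150 °C) cleaves the O–methyl bond by nucleophilic attack of chloride, so no acyl substitution at the hindered carbonyl is needed. The carboxylate of 16 then loses CO2 in the same pot, returning to the route at 17 without any new isolated compound.

**Further compounds**

F1 | step 8 | methyl 3-[4-(benzyloxy)benzyl]-2-{2-[3-(benzyloxy)-4-(4-(benzyloxy)benzyl)phenyl]ethyl}-4,6-dioxocyclohexane-1-carboxylate (diastereomer mixture) | COC(=O)C1C(=O)CC(=O)C(Cc2ccc(OCc3ccccc3)cc2)C1CCc1ccc(Cc2ccc(OCc3ccccc3)cc2)c(OCc2ccccc2)c1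
F2 | step 11 | 4,6-bis[4-(benzyloxy)benzyl]-5-{2-[3-(benzyloxy)-4-(4-(benzyloxy)benzyl)phenyl]ethyl}-3-methoxy-6-(phenylselanyl)cyclohex-2-en-1-one (diastereomer mixture) | COC1=CC(=O)C(Cc2ccc(OCc3ccccc3)cc2)([Se]c2ccccc2)C(CCc2ccc(Cc3ccc(OCc4ccccc4)cc3)c(OCc3ccccc3)c2)C1Cc1ccc(OCc2ccccc2)cc1
F0 | step 9 | none | none
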